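Ring A (C1, C2, C3, C4, C5, C10; halimane numbering, ring B = C5–C10) contains a γ,δ-unsaturated acid, HO2C–C4–C5–C10=C1, the retron of a Claisen rearrangement. Ring A is therefore closed last by an Ireland–Claisen ring contraction: the silyl ketene acetal of a 3-methyl-6-(cyclohexenyl)-δ-valerolactone rearranges through a ring-enforced boat, forming the C4–C5 bond, the quaternary C4, the C5 stereocentre and the C1=C10 alkene in one operation, the lactone carbinol carbon (future C1) relaying its chirality to both new centres. The precursor is a ring B cyclohexenyl lactone whose C8/C9 centres come from asymmetric conjugate addition and Mukaiyama–Michael trapping.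

Key step: step 9

Remarks on the chemistry (assumptions):
- Halimane numbering is used for the target carbons throughout: ring A = C1, C2, C3, C4, C5, C10; ring B = C5, C6, C7, C8, C9, C10; side chain C11–C15 on C9.
- In step 1 the ligand enantiomer is the one that delivers the 3S centre; should the sense of induction prove opposite, its mirror image is used.
- Methyl 4-bromo-2-methylbutanoate is used as the racemate; the methyl-bearing centre it brings is erased by enolisation in step 9, so 14–16 carry no descriptor there.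

Step 1
Reactants: 1 2-methylcyclohex-2-en-1-one
Product: 3 (S)-trimethyl[(2,3-dimethylcyclohex-1-en-1-yl)oxy]silane, via dimethylaluminium enolate 2 (not isolated)
Conditions: Me3Al, copper thiophene-2-carboxylate CuO2CC4H3S (2 mol%), O,O'-(S)-1,1'-binaphthyl-2,2'-diyl N,N-bis[(R)-1-phenylethyl]phosphoramidite (4 mol%), Et2O, −30 °C; then TMSOTf, THF, 0 °C
Reagents that add atoms: trimethylaluminium C[Al](C)C; trimethylsilyl trifluoromethanesulfonate C[Si](C)(C)OS(=O)(=O)C(F)(F)F
Why: Copper-catalysed asymmetric conjugate addition of a methyl group sets C8 under ligand control, and O-silylation of the enolate fixes the tetrasubstituted enol ether needed for the next C–C bond.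

Step 2
Reactants: 3 (S)-trimethyl[(2,3-dimethylcyclohex-1-en-1-yl)oxy]silane; 4 methyl vinyl ketone
Product: 6 (2R,3S)-2,3-dimethyl-2-(3-oxobutyl)cyclohexan-1-one, via silyl enol ether 5 (not isolated)
Conditions: HNTf2 (2 mol%), CH2Cl2, −78 °C; then 1 M HCl, THF, 0 °C
Reagents that add atoms: methyl vinyl ketone CC(=O)C=C
Why: In this Mukaiyama–Michael addition the enone should approach the enol ether face anti to the pseudoaxial C8 methyl, so the quaternary C9 forms with its methyl cis to the C8 methyl, as in Robinson annulations of 2,3-dimethylcyclohexanone.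

Step 3
Reactants: 6 (2R,3S)-2,3-dimethyl-2-(3-oxobutyl)cyclohexan-1-one; 7 triethyl phosphonoacetate
Product: 8 ethyl (2E)-5-[(1R,2S)-1,2-dimethyl-6-oxocyclohexyl]-3-methylpent-2-enoate
Conditions: NaH, THF, 0 → 50 °C
Reagents that add atoms: triethyl phosphonoacetate CCOC(=O)CP(=O)(OCC)OCC
Why: The Horner–Wadsworth–Emmons olefination should react only at the unhindered methyl ketone, not at the α-quaternary ring ketone, and should favour the E enoate, any minor Z isomer being removed by chromatography.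

Step 4
Reactants: 8 ethyl (2E)-5-[(1R,2S)-1,2-dimethyl-6-oxocyclohexyl]-3-methylpent-2-enoate
Product: 9 ethyl (2E)-5-[(1R,6S)-1,6-dimethyl-2-(trifluoromethylsulfonyloxy)cyclohex-2-en-1-yl]-3-methylpent-2-enoate
Conditions: Tf2O, 2,6-di-tert-butyl-4-methylpyridine, CH2Cl2, 0 °C → rt
Reagents that add atoms: trifluoromethanesulfonic anhydride O=S(=O)(OS(=O)(=O)C(F)(F)F)C(F)(F)F
Why: Enol triflation with a hindered pyridine base can only give the C10=C5 triflate because C9 is quaternary, and it avoids strong bases that would deprotonate the enoate.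

Step 5
Reactants: 9 ethyl (2E)-5-[(1R,6S)-1,6-dimethyl-2-(trifluoromethylsulfonyloxy)cyclohex-2-en-1-yl]-3-methylpent-2-enoate
Product: 10 (5S,6R)-6-[(3E)-5-hydroxy-3-methylpent-3-en-1-yl]-5,6-dimethylcyclohex-1-en-1-yl trifluoromethanesulfonate
Conditions: DIBAL-H (i-Bu2AlH, 2.2 equiv), CH2Cl2, −78 °C; aq. potassium sodium tartrate
Reagents that add atoms: none
Why: 1,2-Reduction of the enoate should give the E allylic alcohol, alkenyl triflates being tolerant of DIBAL-H at low temperature.

Step 6
Reactants: 10 (5S,6R)-6-[(3E)-5-hydroxy-3-methylpent-3-en-1-yl]-5,6-dimethylcyclohex-1-en-1-yl trifluoromethanesulfonate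
Product: 11 (5S,6R)-6-[(3E)-5-(tert-butyldimethylsilyloxy)-3-methylpent-3-en-1-yl]-5,6-dimethylcyclohex-1-en-1-yl trifluoromethanesulfonate
Conditions: TBSCl, imidazole, DMF, rt
Reagents that add atoms: tert-butyldimethylsilyl chloride CC(C)(C)[Si](C)(C)Cl
Why: Standard silylation masks the primary allylic alcohol for the palladium, borane and enolate steps that follow.

Step 7
Reactants: 11 (5S,6R)-6-[(3E)-5-(tert-butyldimethylsilyloxy)-3-methylpent-3-en-1-yl]-5,6-dimethylcyclohex-1-en-1-yl trifluoromethanesulfonate; 12 methyl 4-bromo-2-methylbutanoate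
Product: 14 methyl 5-{(5S,6R)-6-[(3E)-5-(tert-butyldimethylsilyloxy)-3-methylpent-3-en-1-yl]-5,6-dimethylcyclohex-1-en-1-yl}-2-methyl-5-oxopentanoate, via alkylzinc bromide 13 (not isolated)
Conditions: 12, Zn dust, LiCl, THF, 50 °C; then 11, Pd(PPh3)4 (5 mol%), CO (1 atm), THF–NMP, 50 °C
Reagents that add atoms: methyl 4-bromo-2-methylbutanoate COC(=O)C(C)CCBr (as its zinc reagent 13, COC(=O)C(C)CC[Zn]Br); carbon monoxide [C-]#[O+]
Why: In this carbonylative Negishi coupling, oxidative addition of the alkenyl triflate, CO insertion and transmetalation with the ester-bearing alkylzinc should give the enone carrying C1–C4, with the silyl ether and ester untouched.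

Step 8
Reactants: 14 methyl 5-{(5S,6R)-6-[(3E)-5-(tert-butyldimethylsilyloxy)-3-methylpent-3-en-1-yl]-5,6-dimethylcyclohex-1-en-1-yl}-2-methyl-5-oxopentanoate
Product: 16 (6R)-6-{(5S,6R)-6-[(3E)-5-(tert-butyldimethylsilyloxy)-3-methylpent-3-en-1-yl]-5,6-dimethylcyclohex-1-en-1-yl}-3-methyltetrahydro-2H-pyran-2-one, via hydroxy ester 15 (not isolated)
Conditions: (S)-2-methyl-CBS-oxazaborolidine (20 mol%), catecholborane, PhMe, −78 °C; MeOH, aq. NaHCO3; then PPTS (cat.), PhMe, 60 °C
Reagents that add atoms: none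
Why: Corey–Bakshi–Shibata reduction, with the α-branched cyclohexenyl as the large group, should give the (R)-carbinol (future C1) under reagent control, and mild acid then closes the δ-lactone, whose epimeric methyl-bearing carbon does not matter.

Step 9
Reactants: 16 (6R)-6-{(5S,6R)-6-[(3E)-5-(tert-butyldimethylsilyloxy)-3-methylpent-3-en-1-yl]-5,6-dimethylcyclohex-1-en-1-yl}-3-methyltetrahydro-2H-pyran-2-one
Product: 20 (1S,5R,6S,8aR)-5-[(3E)-5-hydroxy-3-methylpent-3-en-1-yl]-1,5,6-trimethyl-1,2,3,5,6,7,8,8a-octahydronaphthalene-1-carboxylic acid, via lithium enolate 17 (not isolated), via silyl ketene acetal 18 (not isolated), via trimethylsilyl ester 19 (not isolated)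
Conditions: LDA, THF, −78 °C; TMSCl–Et3N, −78 °C → rt; PhMe, 105 °C; then TBAF, THF, rt; aq. NH4Cl/HCl (pH 3)
Reagents that add atoms: none
Why: LDA enolises the lactone and O-silylation gives the cyclic ketene acetal 18, whose geometry is fixed by the ring; on heating, a concerted [3,3] shift breaks the O–C1 bond, forms the C4–C5 bond and moves the alkene from C5=C10 to C1=C10, after which fluoride cleaves the silyl ester and the silyl ether. The closest known reaction type is the Ireland–Claisen ring contraction of ω-alkenyl lactone silyl enolates to cycloalkenecarboxylic acids, together with the related dioxanone-to-dihydropyran rearrangement. Ring A (C1, C2, C3, C4, C5, C10) closes by sigmatropic C4–C5 bond formation inside a bicyclo[2.2.2]-like array in which a chair is geometrically impossible and only the boat is available. C5 is controlled by the (R)-carbinol carbon C1, which can bring only the ring B alkene face syn to the C9 methyl over C4 (suprafacial chirality transfer), and C4 is fixed relative to C5 by the boat and the ring-locked ketene acetal geometry, which place the C4 methyl cis to H5 and the carboxyl cis to C6. The step needs O- over C-silylation and rearrangement in preference to decomposition despite the crowding next to quaternary C9; the TMSCl–Et3N quench, the small hydrogen on C1 that points toward C9 in the reactive rotamer and the unimolecular, ring-constrained nature of the shift should secure this.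

Step 10
Reactants: 20 (1S,5R,6S,8aR)-5-[(3E)-5-hydroxy-3-methylpent-3-en-1-yl]-1,5,6-trimethyl-1,2,3,5,6,7,8,8a-octahydronaphthalene-1-carboxylic acid
Product: 21 (1S,5R,6S,8aR)-5-[(3E)-5-acetoxy-3-methylpent-3-en-1-yl]-1,5,6-trimethyl-1,2,3,5,6,7,8,8a-octahydronaphthalene-1-carboxylic acid
Conditions: Ac2O, pyridine, DMAP (cat.), CH2Cl2, 0 °C → rt; then H2O–THF, rt
Reagents that add atoms: acetic anhydride CC(=O)OC(C)=O
Why: Acylation should occur at the primary allylic alcohol, while the hindered tertiary acid forms at most a mixed anhydride that the aqueous treatment hydrolyses.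

Compound list
1 | 2-methylcyclohex-2-en-1-one | CC1=CCCCC1=O | starting material
2 | dimethylaluminium (S)-2,3-dimethylcyclohex-1-en-1-olate | C[C@H]1CCCC(O[Al](C)C)=C1C | intermediate (not isolated)
3 | (S)-trimethyl[(2,3-dimethylcyclohex-1-en-1-yl)oxy]silane | C[C@H]1CCCC(O[Si](C)(C)C)=C1C | intermediate
4 | methyl vinyl ketone | CC(=O)C=C | starting material
5 | (2R,3S)-2,3-dimethyl-2-[3-(trimethylsilyloxy)but-2-en-1-yl]cyclohexan-1-one | C[Si](C)(C)OC(C)=CC[C@@]1(C)C(=O)CCC[C@@H]1C | intermediate (not isolated)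
6 | (2R,3S)-2,3-dimethyl-2-(3-oxobutyl)cyclohexan-1-one | CC(=O)CC[C@@]1(C)C(=O)CCC[C@@H]1C | intermediate
7 | triethyl phosphonoacetate | CCOC(=O)CP(=O)(OCC)OCC | starting material
8 | ethyl (2E)-5-[(1R,2S)-1,2-dimethyl-6-oxocyclohexyl]-3-methylpent-2-enoate | CCOC(=O)/C=C(\C)CC[C@@]1(C)C(=O)CCC[C@@H]1C | intermediate
9 | ethyl (2E)-5-[(1R,6S)-1,6-dimethyl-2-(trifluoromethylsulfonyloxy)cyclohex-2-en-1-yl]-3-methylpent-2-enoate | CCOC(=O)/C=C(\C)CC[C@@]1(C)C(OS(=O)(=O)C(F)(F)F)=CCC[C@@H]1C | intermediate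
10 | (5S,6R)-6-[(3E)-5-hydroxy-3-methylpent-3-en-1-yl]-5,6-dimethylcyclohex-1-en-1-yl trifluoromethanesulfonate | OC/C=C(\C)CC[C@@]1(C)C(OS(=O)(=O)C(F)(F)F)=CCC[C@@H]1C | intermediate
11 | (5S,6R)-6-[(3E)-5-(tert-butyldimethylsilyloxy)-3-methylpent-3-en-1-yl]-5,6-dimethylcyclohex-1-en-1-yl trifluoromethanesulfonate | CC(C)(C)[Si](C)(C)OC/C=C(\C)CC[C@@]1(C)C(OS(=O)(=O)C(F)(F)F)=CCC[C@@H]1C | intermediate
12 | methyl 4-bromo-2-methylbutanoate (racemic) | COC(=O)C(C)CCBr | starting material
13 | (4-methoxy-3-methyl-4-oxobutyl)zinc bromide | COC(=O)C(C)CC[Zn]Br | intermediate (not isolated)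
14 | methyl 5-{(5S,6R)-6-[(3E)-5-(tert-butyldimethylsilyloxy)-3-methylpent-3-en-1-yl]-5,6-dimethylcyclohex-1-en-1-yl}-2-methyl-5-oxopentanoate (both epimers at C2 of the pentanoate) | COC(=O)C(C)CCC(=O)C1=CCC[C@H](C)[C@@]1(C)CC/C(C)=C/CO[Si](C)(C)C(C)(C)C | intermediate
15 | methyl (5R)-5-{(5S,6R)-6-[(3E)-5-(tert-butyldimethylsilyloxy)-3-methylpent-3-en-1-yl]-5,6-dimethylcyclohex-1-en-1-yl}-5-hydroxy-2-methylpentanoate (both epimers at C2) | COC(=O)C(C)CC[C@@H](O)C1=CCC[C@H](C)[C@@]1(C)CC/C(C)=C/CO[Si](C)(C)C(C)(C)C | intermediate (not isolated)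
16 | (6R)-6-{(5S,6R)-6-[(3E)-5-(tert-butyldimethylsilyloxy)-3-methylpent-3-en-1-yl]-5,6-dimethylcyclohex-1-en-1-yl}-3-methyltetrahydro-2H-pyran-2-one (both epimers at C3) | CC1CC[C@@H](OC1=O)C2=CCC[C@H](C)[C@@]2(C)CC/C(C)=C/CO[Si](C)(C)C(C)(C)C | intermediate
17 | lithium enolate of lactone 16 | CC1=C(O[Li])O[C@H](CC1)C2=CCC[C@H](C)[C@@]2(C)CC/C(C)=C/CO[Si](C)(C)C(C)(C)C | intermediate (not isolated)
18 | trimethylsilyl ketene acetal of lactone 16, (2R)-2-(cyclohexenyl)-5-methyl-6-(trimethylsilyloxy)-3,4-dihydro-2H-pyran | CC1=C(O[Si](C)(C)C)O[C@H](CC1)C2=CCC[C@H](C)[C@@]2(C)CC/C(C)=C/CO[Si](C)(C)C(C)(C)C | intermediate (not isolated)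
19 | trimethylsilyl (1S,5R,6S,8aR)-5-[(3E)-5-(tert-butyldimethylsilyloxy)-3-methylpent-3-en-1-yl]-1,5,6-trimethyl-1,2,3,5,6,7,8,8a-octahydronaphthalene-1-carboxylate | CC(C)(C)[Si](C)(C)OC/C=C(\C)CC[C@@]1(C)C2=CCC[C@](C)(C(=O)O[Si](C)(C)C)[C@@H]2CC[C@@H]1C | intermediate (not isolated)
20 | (1S,5R,6S,8aR)-5-[(3E)-5-hydroxy-3-methylpent-3-en-1-yl]-1,5,6-trimethyl-1,2,3,5,6,7,8,8a-octahydronaphthalene-1-carboxylic acid | OC/C=C(\C)CC[C@@]1(C)C2=CCC[C@](C)(C(=O)O)[C@@H]2CC[C@@H]1C | intermediate
21 | (1S,5R,6S,8aR)-5-[(3E)-5-acetoxy-3-methylpent-3-en-1-yl]-1,5,6-trimethyl-1,2,3,5,6,7,8,8a-octahydronaphthalene-1-carboxylic acid (CNP0276297.2) | CC(=O)OC/C=C(\C)CC[C@@]1(C)C2=CCC[C@](C)(C(=O)O)[C@@H]2CC[C@@H]1C | target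

Total step count: 10
Longest linear sequence: 10 steps (from 1)

Steps most likely to fail

Step 9. The forced boat pushes the silyloxy group of the ketene acetal against the substituents of quaternary C9. The sigmatropic shift may therefore be slowed enough for C-silylation, desilylation or thermal decomposition of the ketene acetal to take over. The fallback closes ring A by a cycloaddition and sets out from 11. Stille coupling with tributyl(vinyl)stannane (Pd(PPh3)4, LiCl, THF, 65 °C) would give the 1-vinylcyclohexene diene F1. A Diels–Alder reaction with methacrolein (Me2AlCl, CH2Cl2, −78 °C, or a cationic oxazaborolidine Lewis acid if reagent control of the diene face is needed) would give the ring A aldehyde F2, the formyl-bearing carbon bonding to C5. Pinnick oxidation (NaClO2, NaH2PO4, 2-methyl-2-butene, t-BuOH–H2O) would give the silyl ether acid F3, and TBAF in THF would bring the route back at 20. In this fallback the C4/C5 configuration rests on the endo/exo and facial preferences of the cycloaddition, not on chirality transfer from C1, so diastereomers may have to be separated.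

Step 7. At the hindered alkenylpalladium intermediate, CO insertion or transmetalation may be slow, so that direct, non-carbonylative coupling or reduction of the triflate competes. The fallback builds the C10–C1 bond by a chromium-mediated carbonyl addition and sets out from 11. Nozaki–Hiyama–Kishi coupling with methyl 5-oxopentanoate (CrCl2, NiCl2 (cat.), DMF, rt) would give the allylic alcohol ester F4 as both carbinol epimers. Dess–Martin oxidation would give the enone ester F5. CBS reduction as in step 8 would give the (R)-hydroxy ester F6, which PPTS would close to the unmethylated lactone F7. LDA (THF, −78 °C) would give its lithium enolate F8, and iodomethane would methylate it to return to the route at 16.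

Step 2. Protodesilylation of the tetrasubstituted enol ether, oligomerisation of the enone or incomplete facial control may erode the formation of the quaternary C9 centre. The fallback uses an enolate alkylation and sets out from 3. MeLi (THF, 0 °C) would release the lithium enolate F9. Alkylation with 1,3-dichlorobut-2-ene, again anti to the C8 methyl, would give the vinyl chloride F10 (Wichterle sequence). Hydrolysis of the vinyl chloride in cold concentrated H2SO4 would bring the route back at 6.

Further compounds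
F1 | step 9 | tert-butyl{[(2E)-5-[(1R,6S)-2-ethenyl-1,6-dimethylcyclohex-2-en-1-yl]-3-methylpent-2-en-1-yl]oxy}dimethylsilane | C=CC1=CCC[C@H](C)[C@@]1(C)CC/C(C)=C/CO[Si](C)(C)C(C)(C)C
F2 | step 9 | (1S,5R,6S,8aR)-5-[(3E)-5-(tert-butyldimethylsilyloxy)-3-methylpent-3-en-1-yl]-1,5,6-trimethyl-1,2,3,5,6,7,8,8a-octahydronaphthalene-1-carbaldehyde | CC(C)(C)[Si](C)(C)OC/C=C(\C)CC[C@@]1(C)C2=CCC[C@](C)(C=O)[C@@H]2CC[C@@H]1C
F3 | step 9 | (1S,5R,6S,8aR)-5-[(3E)-5-(tert-butyldimethylsilyloxy)-3-methylpent-3-en-1-yl]-1,5,6-trimethyl-1,2,3,5,6,7,8,8a-octahydronaphthalene-1-carboxylic acid | CC(C)(C)[Si](C)(C)OC/C=C(\C)CC[C@@]1(C)C2=CCC[C@](C)(C(=O)O)[C@@H]2CC[C@@H]1C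
F4 | step 7 | methyl 5-{(5S,6R)-6-[(3E)-5-(tert-butyldimethylsilyloxy)-3-methylpent-3-en-1-yl]-5,6-dimethylcyclohex-1-en-1-yl}-5-hydroxypentanoate (both carbinol epimers) | COC(=O)CCCC(O)C1=CCC[C@H](C)[C@@]1(C)CC/C(C)=C/CO[Si](C)(C)C(C)(C)C
F5 | step 7 | methyl 5-{(5S,6R)-6-[(3E)-5-(tert-butyldimethylsilyloxy)-3-methylpent-3-en-1-yl]-5,6-dimethylcyclohex-1-en-1-yl}-5-oxopentanoate | COC(=O)CCCC(=O)C1=CCC[C@H](C)[C@@]1(C)CC/C(C)=C/CO[Si](C)(C)C(C)(C)C
F6 | step 7 | methyl (5R)-5-{(5S,6R)-6-[(3E)-5-(tert-butyldimethylsilyloxy)-3-methylpent-3-en-1-yl]-5,6-dimethylcyclohex-1-en-1-yl}-5-hydroxypentanoate | COC(=O)CCC[C@@H](O)C1=CCC[C@H](C)[C@@]1(C)CC/C(C)=C/CO[Si](C)(C)C(C)(C)C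
F7 | step 7 | (6R)-6-{(5S,6R)-6-[(3E)-5-(tert-butyldimethylsilyloxy)-3-methylpent-3-en-1-yl]-5,6-dimethylcyclohex-1-en-1-yl}tetrahydro-2H-pyran-2-one | O=C1CCC[C@@H](O1)C2=CCC[C@H](C)[C@@]2(C)CC/C(C)=C/CO[Si](C)(C)C(C)(C)C
F8 | step 7 | lithium enolate of lactone F7 | [Li]OC1=CCC[C@@H](O1)C2=CCC[C@H](C)[C@@]2(C)CC/C(C)=C/CO[Si](C)(C)C(C)(C)C
F9 | step 2 | lithium (S)-2,3-dimethylcyclohex-1-en-1-olate | C[C@H]1CCCC(O[Li])=C1C
F10 | step 2 | (2R,3S)-2-(3-chlorobut-2-en-1-yl)-2,3-dimethylcyclohexan-1-one | CC(Cl)=CC[C@@]1(C)C(=O)CCC[C@@H]1C
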